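**Retrosynthetic overview**
- The target is the (3S,5R,6S)-3-myristoyloxy-5,6-epoxy megastigmane enone. Its C7=C8 bond is made last by Wittig olefination of the C6 formyl oxirane, and that aldehyde comes from ozonolysis of a C6 dienoate chain.
- The strategy rests on the C5–C6 oxirane with a C4 methylene beside it. This is the cycloisomer of a C6 tertiary alcohol next to a C4=C5 alkene, which is the ring of (S)-abscisic acid, where C6 and its oxygen already have the target configuration.
- Key disconnection: the C5–O bond, closed by cobalt-hydride hydrogen-atom transfer to C4 and capture of C5 by the C6 hydroxyl.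
- C3 is set beforehand by reagent-controlled reduction of the ring ketone to the 1′,4′-trans diol, followed by acylation of the secondary alcohol.
- Ring order: the cyclohexane ring is bought with abscisic acid; the oxirane is the only ring closed (step 4).

Key step: step 4

Remark: megastigmane numbering is used (C1 CMe2, C3 carbinol, C5 C-methyl, C6 carrier of the chain, chain C7 onwards; C6 = C1′ and C3 = C4′ of abscisic acid). The 2Z,4E geometry of the abscisate chain is carried as in the natural acid but has no bearing on the target, since the chain is cut at C7=C8 in step 5.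

**Step 1**
Reactants: 1 (S)-(+)-abscisic acid
Product: 2 methyl (S)-abscisate
Conditions: MeI, K2CO3, DMF, rt, dark
Reagents that add atoms: iodomethane, CI
Why: O-alkylation of the potassium carboxylate (SN2 esterification) masks the acid, which would consume borane in step 2, under conditions too mild to touch the tertiary allylic alcohol or the enone.

**Step 2**
Reactants: 2 methyl (S)-abscisate
Product: 3 methyl abscisate 1′,4′-trans-diol (1′S,4′S)
Conditions: (R)-2-methyl-CBS-oxazaborolidine (20 mol %), catecholborane, toluene, −78 °C; aq. NaHCO3 work-up
Reagents that add atoms: none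
Why: In this Corey–Bakshi–Shibata reduction the oxazaborolidine–borane complex binds the ketone with the C3′=C2′ alkenyl flank as the large group, so the (R)-catalyst should deliver hydride to the face that gives the 4′S carbinol (C3), trans to the C1′ hydroxyl, by reagent control, while ester and alkenes are left alone at −78 °C.

**Step 3**
Reactants: 3 methyl abscisate 1′,4′-trans-diol; 4 myristoyl chloride
Product: 5 methyl abscisate 1′,4′-trans-diol 4′-myristate
Conditions: pyridine, DMAP (cat.), CH2Cl2, 0 °C
Reagents that add atoms: none
Why: DMAP-catalysed acylation (nucleophilic acyl substitution) should take place only at the secondary allylic alcohol, because the tertiary C6 hydroxyl sits between two fully substituted carbons; no stereocentre is touched.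

**Step 4**
Reactants: 5 methyl abscisate 1′,4′-trans-diol 4′-myristate
Product: 6 methyl (3S,5R,6S)-5,6-epoxy dienoate 3-myristate
Conditions: Co(salen) complex N,N′-bis(3,5-di-tert-butylsalicylidene)-1,2-cyclohexanediaminocobalt (divalent cobalt, 5 mol %), N-fluoro-2,4,6-trimethylpyridinium triflate, PhSiH3, acetone, 0 °C to rt; aq. NaHCO3 quench
Reagents that add atoms: none
Why: The cobalt complex is oxidised by the N-fluoropyridinium salt and converted by PhSiH3 into a cobalt hydride (trivalent cobalt), which transfers a hydrogen atom to C4, the less substituted carbon of the C4=C5 alkene, leaving the tertiary C5 radical. That radical is caught by cobalt and oxidised to an alkylcobalt at the tetravalent level, a C5 cation equivalent, which the C6 hydroxyl displaces in a 3-exo-tet closure that forms the C5–O bond and the oxirane. The closest known reaction type is the cobalt salen-catalysed hydrogen-atom-transfer radical–polar crossover cycloisomerisation of tertiary allylic alcohols to epoxides, and 5 is a tertiary allylic alcohol with a trisubstituted alkene of that class. The new C5 stereocentre is controlled by the C6 oxygen, whose configuration comes from (S)-abscisic acid: an oxirane on a six-membered ring can only be cis-fused, so the oxygen stays on its own face, C5 should come out R and the oxirane trans to the C3 ester. The step needs hydrogen transfer to the ring alkene and not to the chain, which the electron-rich trisubstituted C4=C5 bond (Markovnikov delivery to C4) secures against the electron-poor conjugated dienoate. It also needs closure in preference to a 1,2-shift from C6 to C5, which is favoured by the poor migrating ability of the ester-conjugated dienyl group and is tuned by screening the salen ligand for oxirane over ketone.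

**Step 5**
Reactants: 6 methyl (3S,5R,6S)-5,6-epoxy dienoate 3-myristate
Product: 8 (1R,3S,6S)-6-formyl-1,5,5-trimethyl-7-oxabicyclo[4.1.0]heptan-3-yl tetradecanoate, via secondary ozonide 7 (not isolated)
Conditions: O3, CH2Cl2, −78 °C; then PPh3, −78 °C to rt
Reagents that add atoms: ozone, [O-][O+]=O
Why: In this ozonolysis (1,3-dipolar cycloaddition, Criegee rearrangement to the ozonide, reduction by PPh3) ozone should attack C7=C8, the more electron-rich alkene of the dienoate, and if the enoate C9=C10 bond is cut as well the same aldehyde results, while the oxirane, the esters and the non-enolisable C6 are inert.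

**Step 6**
Reactants: 8 epoxy aldehyde; 9 1-(triphenylphosphoranylidene)propan-2-one
Product: 10 (1R,3S,6S)-1,5,5-trimethyl-6-[(1E)-3-oxobut-1-en-1-yl]-7-oxabicyclo[4.1.0]heptan-3-yl tetradecanoate (target)
Conditions: toluene, 90 °C
Reagents that add atoms: none
Why: Wittig olefination with a ketone-stabilised ylide should give the E-enone; the aldehyde has no α-hydrogen and cannot epimerise, and the neutral ylide leaves the oxirane and the myristate untouched.

**Compound list**
1 | (S)-(+)-abscisic acid | O=C1CC(C)(C)[C@@](O)(/C=C/C(C)=C\C(=O)O)C(C)=C1 | starting material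
2 | methyl (S)-abscisate | O=C1CC(C)(C)[C@@](O)(/C=C/C(C)=C\C(=O)OC)C(C)=C1 | intermediate
3 | methyl (2Z,4E)-5-[(1S,4S)-1,4-dihydroxy-2,6,6-trimethylcyclohex-2-en-1-yl]-3-methylpenta-2,4-dienoate (1′,4′-trans-diol) | O[C@H]1CC(C)(C)[C@@](O)(/C=C/C(C)=C\C(=O)OC)C(C)=C1 | intermediate
4 | myristoyl chloride (tetradecanoyl chloride) | CCCCCCCCCCCCCC(=O)Cl | starting material
5 | methyl (2Z,4E)-5-[(1S,4S)-1-hydroxy-2,6,6-trimethyl-4-(tetradecanoyloxy)cyclohex-2-en-1-yl]-3-methylpenta-2,4-dienoate | CCCCCCCCCCCCCC(=O)O[C@H]1CC(C)(C)[C@@](O)(/C=C/C(C)=C\C(=O)OC)C(C)=C1 | intermediate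
6 | methyl (2Z,4E)-3-methyl-5-[(1S,4S,6R)-2,2,6-trimethyl-4-(tetradecanoyloxy)-7-oxabicyclo[4.1.0]heptan-1-yl]penta-2,4-dienoate | CCCCCCCCCCCCCC(=O)O[C@H]1CC(C)(C)[C@]2(/C=C/C(C)=C\C(=O)OC)O[C@]2(C)C1 | intermediate
7 | secondary ozonide (1,2,4-trioxolane) across C7/C8 of 6, epimers at the two trioxolane carbons | CCCCCCCCCCCCCC(=O)O[C@H]1CC(C)(C)[C@]2(C3OOC(O3)/C(C)=C\C(=O)OC)O[C@]2(C)C1 | intermediate
8 | (1R,3S,6S)-6-formyl-1,5,5-trimethyl-7-oxabicyclo[4.1.0]heptan-3-yl tetradecanoate | CCCCCCCCCCCCCC(=O)O[C@H]1CC(C)(C)[C@]2(C=O)O[C@]2(C)C1 | intermediate
9 | 1-(triphenylphosphoranylidene)propan-2-one | CC(=O)C=P(c1ccccc1)(c1ccccc1)c1ccccc1 | starting material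
10 | (1R,3S,6S)-1,5,5-trimethyl-6-[(1E)-3-oxobut-1-en-1-yl]-7-oxabicyclo[4.1.0]heptan-3-yl tetradecanoate | CCCCCCCCCCCCCC(=O)O[C@H]1CC(C)(C)[C@]2(/C=C/C(C)=O)O[C@]2(C)C1 | target

Total step count: 6
Longest linear sequence: 6 steps (1 to 10)

**Steps most likely to fail**

1. Step 4. What may go wrong: hydrogen-atom transfer to the conjugated chain instead of the ring alkene, or migration of a C6 substituent to C5 (dienyl shift or ring contraction) outrunning C–O closure, so that a ketone forms in place of the oxirane.

2. Step 2. What may go wrong: poor facial selectivity at the ring ketone, because the two flanks differ little in size and the bias of the ring may oppose the catalyst, so that the cis-diol forms alongside the trans-diol. The fallback replaces reagent control by an unselective reduction made stereoconvergent; it sets out from 2 and comes back at 5. Luche reduction (NaBH4, CeCl3·7H2O, MeOH, −78 °C) would give both carbinol epimers, separable on silica. The trans-diol 3 would enter step 3. The cis-diol F1 would be esterified with inversion at the secondary allylic carbon under Mitsunobu conditions (myristic acid, PPh3, DIAD, THF, 0 °C) to give 5 directly.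

3. Step 6. What may go wrong: sluggish addition of the stabilised ylide to the hindered aldehyde on the fully substituted oxirane carbon, with decomposition of the epoxy aldehyde on prolonged heating. The fallback builds the enone by aldol addition and elimination instead of olefination; it sets out from 8 and comes back at 10. The lithium enolate of acetone (LiN(iPr)2, acetone, THF, −78 °C) should add to the aldehyde much faster than to the esters, giving the β-hydroxy ketone F2 as a mixture of carbinol epimers. Mesylation and E1cB elimination (MsCl, Et3N, then DBU, CH2Cl2, 0 °C) should then give the E-enone 10.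

**Further compounds**
F1 | step 2 | methyl (2Z,4E)-5-[(1S,4R)-1,4-dihydroxy-2,6,6-trimethylcyclohex-2-en-1-yl]-3-methylpenta-2,4-dienoate (1′,4′-cis-diol) | O[C@@H]1CC(C)(C)[C@@](O)(/C=C/C(C)=C\C(=O)OC)C(C)=C1
F2 | step 6 | (1R,3S,6R)-6-(1-hydroxy-3-oxobutyl)-1,5,5-trimethyl-7-oxabicyclo[4.1.0]heptan-3-yl tetradecanoate (carbinol epimers) | CCCCCCCCCCCCCC(=O)O[C@H]1CC(C)(C)[C@]2(C(O)CC(C)=O)O[C@]2(C)C1
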